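Amounts of target, counted in percent of the substrate charged, can be compared between flasks with different charges, and they were what I compared.

| flask | substrate | temperature | remark | time |
|---|---|---|---|---|
| midnight | 2.1 M | −25 °C | run made earlier |  |
| spring | 2.1 M | 2 °C | run made earlier |  |
| cedar | 1.5 M | −5 °C |  | 40 min |
| ash | 1.5 M | −20 °C |  | 40 min |
| larch | 1.5 M | 25 °C |  | 40 min |
| elm | 1.5 M | 10 °C |  | 40 min |

| run | time / min | target / % |
|---|---|---|
| midnight | 6.00 | 0.4 |
| midnight | 20.0 | 1.5 |
| midnight | 40.0 | 1.6 |
| midnight | 50.0 | 2.8 |
| midnight | 80.0 | 2.0 |
| midnight | 120 | 4.1 |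
| spring | 2.50 | 4.1 |
| spring | 8.00 | 9.9 |
| spring | 15.0 | 12.5 |
| spring | 20.0 | 13.5 |
| spring | 30.0 | 12.8 |
| spring | 40.0 | 11.3 |

(readings scatter by 0.5 percentage points)

- percent here means substrate units held: one self-condensation product counts as two
- what may be going on: target <-> isomer of the product B; 2 substrate -> self-condensation product; substrate <-> isomer of the product A; substrate <-> target

- the flask with the highest amount of target, in percent of the substrate charged ("all alike" if they lie within 1.5 percentage points) (cedar / ash / larch / elm / all alike)
- final target, as a percentage of the substrate charged, in cedar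
- final target, as a percentage of the substrate charged, in ash
- final target, as a percentage of the substrate charged, in larch
- final target, as a percentage of the substrate charged, in elm

Early in a run the target rises along a nearly straight line, so I compared slopes at the start. I took the turning of substrate into target as first order, so that a slope in percent of the charge carries over between charges. The first spring reading gave a slope r of 0.0164 min⁻¹, and the last midnight reading gave 3.42 × 10⁻⁴ min⁻¹, far slower. The clock slope g, the natural logarithm of that ratio per kelvin between the runs, came to 0.143 K⁻¹. With it, a time t at temperature T is worth θ = t·exp(g(T − T_spring)) on the spring clock, which is a time–temperature shift.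

Cedar's 40 min was worth 14.7 min. The straight line without any bend, rθ, gave what I took as a ceiling of 24.0 %. For a floor I took the spring reading nearest that clock time, 12.5 % at 15.0 min, since spring carried more substrate and I expected it to lose more to self-condensation. To tighten the ceiling, I supposed that the whole gap of 12 percentage points was condensation loss, scaling with the charge. That brought the ceiling down to 15.8 %.

Ash's clock stopped at 1.71 min, earlier than cedar's. Elm's stopped at 126 min and larch's at 1080 min, both later than the last spring reading at 40.0 min, when target had already fallen from 13.5 % to 11.3 %. So I chose cedar.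

The forecast also named cedar, with 14 % there, “near its maximum at 40 min”, 3.9 % in ash, 7 % in elm and 2 % in larch.

Cedar gave 14.1 %, above my floor and below my ceiling, and it held more target than any other flask, with 6.16 % in elm and 3.84 % in larch.

    target ⇌ isomer of the product B (K = 22.1, k = 0.0278 min⁻¹, Ea = 83.0 kJ mol⁻¹, ΔH = −14.0 kJ mol⁻¹)
    2 substrate → self-condensation product (k = 0.0255 M⁻¹ min⁻¹, Ea = 70.0 kJ mol⁻¹)
    substrate ⇌ isomer of the product A (K = 0.770, k = 0.234 min⁻¹, Ea = 87.0 kJ mol⁻¹, ΔH = −41.0 kJ mol⁻¹)
    substrate ⇌ target (K = 0.150, k = 0.438 min⁻¹, Ea = 88.0 kJ mol⁻¹, ΔH = −13.0 kJ mol⁻¹)
    (constants at 25 °C)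

With the back reaction of target to substrate struck out, cedar gives 24.3 %. Using g once more, ash's 1.71 min on the spring clock gives 2.80 % along the straight line, and ash held 2.95 %.

(The earlier runs and the new flask were computed with constants of no real substance, and the scatter is random.)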